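In a one-step world E climbs to a level and stays there, but in the alder run it falls from 36.3% at 12.0 h to 17.6% at 192 h while Z climbs to 43.4%. If you repeat a run, then, watch Z as closely as E.

| flask | X | D | J | temperature | remark | time |
|---|---|---|---|---|---|---|
| larch | 1.3 M | 1.4 M | 0.60 M | 35 °C | run made earlier |  |
| alder | 3 M | 1.4 M | 0.60 M | 70 °C | run made earlier |  |
| south | 2.0 M | 1.40 M | 0.600 M | 100 °C |  | 40 h |
| south-east | 2.0 M | 1.40 M | 0.600 M | 70 °C |  | 40 h |
| north-east | 2.0 M | 1.40 M | 0.600 M | 40 °C |  | 40 h |

| run | time / h | E / % | Z / % |
|---|---|---|---|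
| larch | 72.0 | 5.3 | 0.9 |
| larch | 120 | 8.9 | 1.1 |
| larch | 192 | 12.6 | 0 |
| larch | 288 | 16.7 | 0 |
| larch | 360 | 19.8 | 0.7 |
| larch | 600 | 26.4 | 0.7 |
| larch | 960 | 32.5 | 3.0 |
| alder | 12.0 | 36.3 | 2.4 |
| alder | 20.0 | 34.6 | 5.9 |
| alder | 40.0 | 31.0 | 15.1 |
| alder | 48.0 | 28.5 | 18.1 |
| alder | 72.0 | 24.7 | 26.6 |
| alder | 120 | 20.8 | 36.4 |
| alder | 192 | 17.6 | 43.4 |

(each reading ± 0.5 percentage points)



- the flask that comes out highest in amount of E, in percent of the X charged, or "all alike" when all lie within 1.5 percentage points (south / south-east / north-east / all alike)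
- E at the end, in percent of the X charged, south
- E at the end, in percent of the X charged, south-east
- E at the end, in percent of the X charged, north-east

We keep a ledger of D, taking it as the limiting reagent of Z with one D in each Z, and we work it for south-east, which shares the temperature of alder.

1. South-east opens with D at 1.40 M, which is 70.0% of the X charged. We take this as the ceiling on Z.
2. At its last reading, alder holds Z at 1.30 M and E plus Z at 1.83 M, above the D charged. We read this as E holding no D.
3. We replace the Z curve by its mean slope up to 40.0 h. This drain, the Z made per hour as a share of the X charged, averaged from the start, reads 0.00377 h⁻¹.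
4. The mean has an error: at 20.0 h it gives 7.54% against a reading of 5.9%. It serves for the end of the span, not the middle.
5. Carried to south-east, the drain books 15.1% as Z by 40 h, leaving 55 percentage points under the ceiling.
6. Alder's E plus Z at that time is 46.1%. Taking the drain off gives back alder's own E reading, and on that borrowed figure our books close with E at 31.0% in south-east.
7. In larch, the same mean is 0.00828 of alder's, as a reading with its scatter. Over 40 h that books 0.125% as Z, and we book this figure for north-east, whose temperature lies near larch's.

The forecast names south-east, with E at 32% in south, 42% in south-east and 6.3% in north-east, and says of south “Z probably reaches equilibrium”. Our south-east figure is lower than its figure.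

The flasks give E at 3.61% in south, 25.8% in south-east and 7.52% in north-east, so south-east is highest.

    D → G (k = 0.0420 h⁻¹, Ea = 120 kJ mol⁻¹)
    E + G → Z (k = 0.0210 M⁻¹ h⁻¹, Ea = 91.0 kJ mol⁻¹)
    X + J → Q (k = 2.50 M⁻¹ h⁻¹, Ea = 86.0 kJ mol⁻¹)
    X ⇌ E (K = 0.920, k = 0.150 h⁻¹, Ea = 119 kJ mol⁻¹, ΔH = −41.0 kJ mol⁻¹)
    (constants at 70 °C)

South-east holds Z at 14.6% at 40.0 h, beside the 15.1% booked by the drain, and E stands below our 31.0%. In north-east the length of the run is one part of what keeps E low: E stands at 7.52% at 40.0 h and at 39.5% in a run ten times as long. The step between X and E has there a relaxation half-life, both ways together, of 197 h, long against the 40 h of the run. For north-east left ten times as long, larch's drain, read at 35 °C, books 1.25%, and the flask holds Z at 2.16% at 400 h.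

The earlier runs and the new flask are calculated from invented constants.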